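Ring D (the cyclohexadienone) is built de novo instead of being imported as an arene. Ring D is joined through its C4 to the exocyclic methide carbon, which also bears the phenyl and ring A C5 (between aryl-bearing C4 and alkynyl-bearing C6). A 3-aryl-3-phenylpropanal therefore already contains the methide carbon plus ring D C4 and C3. Amine-catalysed Michael addition of this aldehyde to methyl vinyl ketone, then aldol condensation, adds ring D C5, C6, C1 and C2, so two C–C bonds and the six-membered ring arise in one operation. The precursor is the racemic bis(methoxymethyl) ether 13; two dehydrogenations and an acetal cleavage then finish the target.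

Key step: step 9

Remark 1: The target is taken exactly as drawn, with an unsubstituted phenyl on the methide carbon and no configurational element (ring D is symmetric about the exocyclic double bond); every sp3 stereocentre of the intermediates is formed without control and is erased by step 12.
Remark 2: Ring A numbering follows the target: C1 (CH3), C4 (4-hydroxyphenyl), C5 (methide carbon), C6 (alkynyl). The contiguous substituents at C4, C5 and C6 need three contiguous handles, which a 3,4-dihalotoluene cannot supply, so ring A is taken from 5-bromo-2-methylphenol (bromide for C4, new formyl group for C5, phenol/triflate for C6).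
Remark 3: Both spectator phenols are carried as methoxymethyl ethers rather than methyl ethers, so that no boron trihalide is brought near the 2-alkynylbiaryl unit.
Remark 4: ArA = 6-[4-(methoxymethoxy)phenyl]-2-{[4-(methoxymethoxy)phenyl]ethynyl}-3-methylphenyl, bonded through its C1 (= ring A C5 of the target).

Step 1
Reactants: 1 5-bromo-2-methylphenol
Product: 2 6-bromo-2-hydroxy-3-methylbenzaldehyde
Conditions: MgCl2, Et3N, (CH2O)n, MeCN, reflux; then aq. HCl
Reagents that add atoms: paraformaldehyde (as formaldehyde), C=O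
Why: Magnesium-phenoxide-directed ortho-formylation (Casnati–Skattebøl type) can occur only at C6, the single free position ortho to the hydroxyl, and bromophenols are tolerated in this reaction.

Step 2
Reactants: 2 6-bromo-2-hydroxy-3-methylbenzaldehyde; 3 [4-(methoxymethoxy)phenyl]boronic acid
Product: 4 2-hydroxy-6-[4-(methoxymethoxy)phenyl]-3-methylbenzaldehyde
Conditions: Pd(dppf)Cl2 (3 mol %), K2CO3, 1,4-dioxane/H2O, 90 °C
Reagents that add atoms: none
Why: Suzuki–Miyaura coupling at a bromide activated by the ortho formyl group should proceed with the phenol carried as its phenoxide, and the methoxymethyl ether is stable to aqueous carbonate.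

Step 3
Reactants: 4 2-hydroxy-6-[4-(methoxymethoxy)phenyl]-3-methylbenzaldehyde
Product: 5 2-formyl-3-[4-(methoxymethoxy)phenyl]-6-methylphenyl trifluoromethanesulfonate
Conditions: Tf2O, pyridine, CH2Cl2, 0 °C
Reagents that add atoms: trifluoromethanesulfonic anhydride, O=S(=O)(OS(=O)(=O)C(F)(F)F)C(F)(F)F
Why: O-Sulfonylation of the only free hydroxyl with triflic anhydride and pyridine converts the phenol into a cross-coupling handle at the future ring A C6.

Step 4
Reactants: 6 4-(methoxymethoxy)benzaldehyde
Product: 7 1-ethynyl-4-(methoxymethoxy)benzene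
Conditions: MeC(O)C(N2)P(O)(OMe)2, K2CO3, MeOH, 0 °C → rt
Reagents that add atoms: dimethyl (1-diazo-2-oxopropyl)phosphonate, CC(=O)C(=[N+]=[N-])P(=O)(OC)OC
Why: Seyferth–Gilbert homologation in its Ohira–Bestmann form turns a non-enolisable aryl aldehyde into the terminal alkyne under mild carbonate conditions that leave the acetal untouched.

Step 5
Reactants: 5 2-formyl-3-[4-(methoxymethoxy)phenyl]-6-methylphenyl trifluoromethanesulfonate; 7 1-ethynyl-4-(methoxymethoxy)benzene
Product: 8 6-[4-(methoxymethoxy)phenyl]-2-{[4-(methoxymethoxy)phenyl]ethynyl}-3-methylbenzaldehyde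
Conditions: Pd(PPh3)2Cl2 (5 mol %), CuI (10 mol %), Et3N, DMF, 70 °C (degassed)
Reagents that add atoms: none
Why: Sonogashira coupling of an aryl triflate activated by its ortho formyl group with a terminal arylacetylene is the standard entry to 2-alkynylbenzaldehydes.

Step 6
Reactants: 8 6-[4-(methoxymethoxy)phenyl]-2-{[4-(methoxymethoxy)phenyl]ethynyl}-3-methylbenzaldehyde
Product: 9 ethyl (2E)-3-(ArA)prop-2-enoate
Conditions: (EtO)2P(O)CH2CO2Et, NaH, THF, 0 °C → rt
Reagents that add atoms: triethyl phosphonoacetate, CCOC(=O)CP(=O)(OCC)OCC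
Why: Horner–Wadsworth–Emmons olefination of a non-enolisable aromatic aldehyde with a stabilised phosphonate anion should give the E-acrylate, the geometry being irrelevant after the next step.

Step 7
Reactants: 9 ethyl (2E)-3-(ArA)prop-2-enoate; 10 phenylmagnesium bromide
Product: 12 ethyl 3-(ArA)-3-phenylpropanoate (racemic), via silyl ketene acetal 11 (not isolated)
Conditions: CuBr·SMe2 (20 mol %), Me3SiCl, THF, −40 → 0 °C; then aq. NH4Cl
Reagents that add atoms: none
Why: Copper-catalysed, Me3SiCl-accelerated conjugate addition of an aryl Grignard reagent to a cinnamate-type ester is the usual route to 3,3-diarylpropanoates; here the small phenyl nucleophile goes to the crowded β-carbon, the benzylic stereocentre forms racemic, and the silyl ketene acetal is hydrolysed at work-up.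

Step 8
Reactants: 12 ethyl 3-(ArA)-3-phenylpropanoate (racemic)
Product: 13 3-(ArA)-3-phenylpropanal (racemic)
Conditions: i-Bu2AlH (1.1 equiv), CH2Cl2, −78 °C; MeOH, then aq. potassium sodium tartrate (KNaC4H4O6)
Reagents that add atoms: none
Why: Partial reduction of an ethyl ester with i-Bu2AlH at −78 °C should stop at the aluminium hemiacetal, which releases the aldehyde on work-up, while the diarylalkyne and the acetals are inert at this temperature.

Step 9
Reactants: 13 3-(ArA)-3-phenylpropanal (racemic); 14 methyl vinyl ketone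
Product: 18 4-[(ArA)(phenyl)methyl]cyclohex-2-en-1-one (mixture of diastereomers), via diethyl enamine 15 (not isolated), via 1,5-ketoaldehyde 16 (not isolated), via aldol adduct 17 (not isolated)
Conditions: Et2NH (30 mol %), MeCN, rt → 40 °C; then KOH, n-Bu4NOH (cat.), THF/Et2O/H2O, rt
Reagents that add atoms: none
Why: Diethylamine condenses with the unhindered CH2–CHO terminus to give enamine 15, whose β-carbon adds to methyl vinyl ketone, and hydrolysis returns the amine and the 1,5-ketoaldehyde 16; hydroxide then forms the methyl-ketone enolate, which attacks the aldehyde carbonyl, and the β-hydroxy ketone 17 loses water to the conjugated enone. The closest known reaction is the amine-catalysed Robinson-type annulation of α-monosubstituted aldehydes with methyl vinyl ketone, which gives 4-substituted cyclohex-2-enones. The ring closes by a 6-(enolendo)-exo-trig aldol addition. One new stereocentre (ring C4, the former aldehyde α-carbon) arises beside the existing benzylic one and is not controlled, which is harmless because both sp3 carbons become sp2 in steps 10 and 12. The step needs regioselective closure and mono-alkylation: only attack of the methyl-derived enolate on the aldehyde gives a six-membered ring that can dehydrate (the alternatives are four-membered rings), and the α-branched adduct 16 forms an enamine far more slowly than 13, which should suppress a second Michael addition.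

Step 10
Reactants: 18 4-[(ArA)(phenyl)methyl]cyclohex-2-en-1-one (mixture of diastereomers)
Product: 22 4-[(ArA)(phenyl)methyl]phenol (racemic), via α'-selenide 19 (not isolated), via selenoxide 20 (not isolated), via cyclohexadienone tautomer 21 (not isolated)
Conditions: LiN(i-Pr)2 (1.15 equiv), THF, −78 °C; PhSeCl, −78 °C; then 30% H2O2, pyridine, CH2Cl2, 0 °C → rt
Reagents that add atoms: none
Why: Kinetic deprotonation of the enone occurs at the α'-carbon C6, and selenenylation, oxidation and selenoxide syn-elimination (Reich–Sharpless dehydrogenation) give the cross-conjugated dienone, which is the keto tautomer of a phenol and aromatises spontaneously, destroying the ring stereocentre.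

Step 11
Reactants: 22 4-[(ArA)(phenyl)methyl]phenol (racemic)
Product: 23 4-[{6-(4-hydroxyphenyl)-2-[(4-hydroxyphenyl)ethynyl]-3-methylphenyl}(phenyl)methyl]phenol (racemic)
Conditions: conc. HCl (cat.), MeOH/THF, 45 °C
Reagents that add atoms: none
Why: Acid-catalysed acetal exchange with methanol removes both methoxymethyl ethers as dimethoxymethane, and at this oxidation level no cation can form at the triarylmethane carbon, so the neighbouring biaryl and alkyne are not endangered.

Step 12
Reactants: 23 4-[{6-(4-hydroxyphenyl)-2-[(4-hydroxyphenyl)ethynyl]-3-methylphenyl}(phenyl)methyl]phenol (racemic)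
Product: 24 selaginellin A, 4-[{6-(4-hydroxyphenyl)-2-[(4-hydroxyphenyl)ethynyl]-3-methylphenyl}(phenyl)methylidene]cyclohexa-2,5-dien-1-one
Conditions: DDQ (1.05 equiv), 1,4-dioxane, rt
Reagents that add atoms: none
Why: DDQ dehydrogenation of a 4-hydroxytriarylmethane to a fuchsone-type quinone methide abstracts hydride from the methine para to the ring D hydroxyl, the only position whose cation is a protonated quinone methide, and the other two phenols carry no para C–H, so the last stereocentre is removed selectively.

Compound list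
1 | 5-bromo-2-methylphenol | Cc1ccc(Br)cc1O | starting material
2 | 6-bromo-2-hydroxy-3-methylbenzaldehyde | Cc1ccc(Br)c(C=O)c1O | intermediate
3 | [4-(methoxymethoxy)phenyl]boronic acid | COCOc1ccc(B(O)O)cc1 | starting material
4 | 2-hydroxy-6-[4-(methoxymethoxy)phenyl]-3-methylbenzaldehyde | Cc1ccc(-c2ccc(OCOC)cc2)c(C=O)c1O | intermediate
5 | 2-formyl-3-[4-(methoxymethoxy)phenyl]-6-methylphenyl trifluoromethanesulfonate | Cc1ccc(-c2ccc(OCOC)cc2)c(C=O)c1OS(=O)(=O)C(F)(F)F | intermediate
6 | 4-(methoxymethoxy)benzaldehyde | COCOc1ccc(C=O)cc1 | starting material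
7 | 1-ethynyl-4-(methoxymethoxy)benzene | COCOc1ccc(C#C)cc1 | intermediate
8 | 6-[4-(methoxymethoxy)phenyl]-2-{[4-(methoxymethoxy)phenyl]ethynyl}-3-methylbenzaldehyde | O=Cc1c(-c2ccc(OCOC)cc2)ccc(C)c1C#Cc1ccc(OCOC)cc1 | intermediate
9 | ethyl (2E)-3-(ArA)prop-2-enoate | CCOC(=O)/C=C/c1c(-c2ccc(OCOC)cc2)ccc(C)c1C#Cc1ccc(OCOC)cc1 | intermediate
10 | phenylmagnesium bromide | Br[Mg]c1ccccc1 | starting material
11 | 1-ethoxy-3-(ArA)-3-phenyl-1-(trimethylsilyloxy)prop-1-ene (silyl ketene acetal, racemic, double-bond isomers) | CCOC(O[Si](C)(C)C)=CC(c1ccccc1)c1c(-c2ccc(OCOC)cc2)ccc(C)c1C#Cc1ccc(OCOC)cc1 | intermediate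
12 | ethyl 3-(ArA)-3-phenylpropanoate (racemic) | CCOC(=O)CC(c1ccccc1)c1c(-c2ccc(OCOC)cc2)ccc(C)c1C#Cc1ccc(OCOC)cc1 | intermediate
13 | 3-(ArA)-3-phenylpropanal (racemic) | O=CCC(c1ccccc1)c1c(-c2ccc(OCOC)cc2)ccc(C)c1C#Cc1ccc(OCOC)cc1 | intermediate
14 | methyl vinyl ketone (but-3-en-2-one) | C=CC(C)=O | starting material
15 | (E)-N,N-diethyl-3-(ArA)-3-phenylprop-1-en-1-amine (racemic) | CCN(CC)/C=C/C(c1ccccc1)c1c(-c2ccc(OCOC)cc2)ccc(C)c1C#Cc1ccc(OCOC)cc1 | intermediate
16 | 2-[(ArA)(phenyl)methyl]-5-oxohexanal (mixture of diastereomers) | CC(=O)CCC(C=O)C(c1ccccc1)c1c(-c2ccc(OCOC)cc2)ccc(C)c1C#Cc1ccc(OCOC)cc1 | intermediate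
17 | 3-hydroxy-4-[(ArA)(phenyl)methyl]cyclohexan-1-one (mixture of diastereomers) | O=C1CCC(C(c2ccccc2)c2c(-c3ccc(OCOC)cc3)ccc(C)c2C#Cc2ccc(OCOC)cc2)C(O)C1 | intermediate
18 | 4-[(ArA)(phenyl)methyl]cyclohex-2-en-1-one (mixture of diastereomers) | O=C1C=CC(C(c2ccccc2)c2c(-c3ccc(OCOC)cc3)ccc(C)c2C#Cc2ccc(OCOC)cc2)CC1 | intermediate
19 | 4-[(ArA)(phenyl)methyl]-6-(phenylselanyl)cyclohex-2-en-1-one (mixture of diastereomers) | O=C1C=CC(C(c2ccccc2)c2c(-c3ccc(OCOC)cc3)ccc(C)c2C#Cc2ccc(OCOC)cc2)CC1[Se]c1ccccc1 | intermediate
20 | 6-(benzeneseleninyl)-4-[(ArA)(phenyl)methyl]cyclohex-2-en-1-one (mixture of diastereomers) | O=C1C=CC(C(c2ccccc2)c2c(-c3ccc(OCOC)cc3)ccc(C)c2C#Cc2ccc(OCOC)cc2)CC1[Se](=O)c1ccccc1 | intermediate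
21 | 4-[(ArA)(phenyl)methyl]cyclohexa-2,5-dien-1-one (racemic) | O=C1C=CC(C(c2ccccc2)c2c(-c3ccc(OCOC)cc3)ccc(C)c2C#Cc2ccc(OCOC)cc2)C=C1 | intermediate
22 | 4-[(ArA)(phenyl)methyl]phenol (racemic) | Oc1ccc(C(c2ccccc2)c2c(-c3ccc(OCOC)cc3)ccc(C)c2C#Cc2ccc(OCOC)cc2)cc1 | intermediate
23 | 4-[{6-(4-hydroxyphenyl)-2-[(4-hydroxyphenyl)ethynyl]-3-methylphenyl}(phenyl)methyl]phenol (racemic) | Oc1ccc(C(c2ccccc2)c2c(-c3ccc(O)cc3)ccc(C)c2C#Cc2ccc(O)cc2)cc1 | intermediate
24 | selaginellin A | Cc1ccc(-c2ccc(O)cc2)c(C(=C2C=CC(=O)C=C2)c2ccccc2)c1C#Cc1ccc(O)cc1 | target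

Total step count: 12. Longest linear sequence: 11 steps (steps 1, 2, 3, 5, 6, 7, 8, 9, 10, 11, 12); step 4 is a one-step side branch.

Steps most likely to fail

Step 9. The enamine Michael addition has to occur at a carbon next to the crowded diarylmethine, so it may be slow enough for polymerisation of the vinyl ketone or self-aldolisation of the aldehyde to take over. The fallback sets out from aldehyde 13 and forms the first C–C bond by alkylation instead of conjugate addition. Condensation with cyclohexylamine (MgSO4, CH2Cl2) should give the N-cyclohexyl imine F1. Deprotonation with LiN(i-Pr)2 (THF, −78 → 0 °C) and alkylation of the aza-enolate with 2-(2-bromoethyl)-2-methyl-1,3-dioxolane should give the alkylated imine F2. Aqueous oxalic acid then hydrolyses the imine to the dioxolane aldehyde F3, and PPTS in acetone/water at 50 °C removes the ketal. The fallback comes back to the route at ketoaldehyde 16, which is closed to 18 with the same hydroxide treatment.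

Step 7. Delivery of phenyl to a β-carbon shielded by two ortho substituents may be sluggish, so that 1,2-attack on the ester or recovery of the acrylate results. The fallback sets out from aldehyde 8 and uses a far more electrophilic acceptor. Knoevenagel condensation with Meldrum's acid (pyrrolidinium acetate, toluene, 50 °C) should give the arylidene Meldrum's acid F4. Uncatalysed addition of phenylmagnesium bromide (THF, −20 → 0 °C) should give the 5-(diarylmethyl) Meldrum's acid F5. Refluxing ethanol/pyridine then opens and decarboxylates F5, and the fallback comes back to the route at ethyl ester 12.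

Step 10. Regiocontrol in enolate formation may be lost, or electrophilic selenium may transfer to the newly formed phenol or the alkyne during the selenoxide elimination. The fallback sets out from enone 18 and replaces selenium by a Saegusa–Ito oxidation. Kinetic enolisation and silylation (LiN(i-Pr)2, Me3SiCl, THF, −78 °C) should give the 2-silyloxy-1,3-diene F6. Pd(OAc)2 (1 equiv) in MeCN at rt should convert F6 into dienone 21, which tautomerises, and the fallback comes back to the route at phenol 22.

Further compounds
F1 | step 9 | N-cyclohexyl-3-(ArA)-3-phenylpropan-1-imine (racemic) | C1CCC(CC1)N=CCC(c1ccccc1)c1c(-c2ccc(OCOC)cc2)ccc(C)c1C#Cc1ccc(OCOC)cc1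
F2 | step 9 | N-cyclohexyl-2-[(ArA)(phenyl)methyl]-4-(2-methyl-1,3-dioxolan-2-yl)butan-1-imine (mixture of diastereomers) | CC1(CCC(C=NC2CCCCC2)C(c2ccccc2)c2c(-c3ccc(OCOC)cc3)ccc(C)c2C#Cc2ccc(OCOC)cc2)OCCO1
F3 | step 9 | 2-[(ArA)(phenyl)methyl]-4-(2-methyl-1,3-dioxolan-2-yl)butanal (mixture of diastereomers) | CC1(CCC(C=O)C(c2ccccc2)c2c(-c3ccc(OCOC)cc3)ccc(C)c2C#Cc2ccc(OCOC)cc2)OCCO1
F4 | step 7 | 5-[(ArA)methylidene]-2,2-dimethyl-1,3-dioxane-4,6-dione | CC1(C)OC(=O)C(=Cc2c(-c3ccc(OCOC)cc3)ccc(C)c2C#Cc2ccc(OCOC)cc2)C(=O)O1
F5 | step 7 | 5-[(ArA)(phenyl)methyl]-2,2-dimethyl-1,3-dioxane-4,6-dione (racemic) | CC1(C)OC(=O)C(C(c2ccccc2)c2c(-c3ccc(OCOC)cc3)ccc(C)c2C#Cc2ccc(OCOC)cc2)C(=O)O1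
F6 | step 10 | {[4-((ArA)(phenyl)methyl)cyclohexa-1,5-dien-1-yl]oxy}trimethylsilane (mixture of diastereomers) | C[Si](C)(C)OC1=CCC(C(c2ccccc2)c2c(-c3ccc(OCOC)cc3)ccc(C)c2C#Cc2ccc(OCOC)cc2)C=C1
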